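Watch the incoming ligand.

common to all: time 25 min
- Sunday's: starting complex 20 mM; incoming ligand 1.10 equiv; everything together at the start
- Thursday's: starting complex 20 mM; incoming ligand 1.10 equiv (fed, over 5.0 min); all else is in the flask from the start; the feed brings no volume worth counting
- Tuesday's: starting complex 20 mM; incoming ligand 1.10 equiv (in portions, 3, over 5.0 min); first portion at the start, last at 5.0 min
- Monday's: starting complex 20 mM (fed, over 5.0 min); incoming ligand 1.10 equiv; all else is in the flask from the start; the feed brings no volume worth counting

1. which flask leads in amount of side product, in percent of the starting complex charged ("all alike" within 1.5 percentage points) (Sunday's / Thursday's / Tuesday's / Monday's / all alike)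
2. how much side product is there at the end, in percent of the starting complex charged: Sunday's
3. how much side product is there at the end, in percent of the starting complex charged: Thursday's
4. how much side product is there at the end, in percent of the starting complex charged: Tuesday's
5. how much side product is there at the end, in percent of the starting complex charged: Monday's

- a doubled species enters its step squared and goes two at a time
- run time (Sunday's): 25 min

Call the incoming ligand X and the starting complex M. I reckon with two routes for X: exchange with M, at 0.40 M⁻¹ s⁻¹ times [M][X], and self-condensation, at 2 times 3.4 M⁻¹ s⁻¹ times [X] squared. At the charged M the two run level at X* = 1.18 mM, the crossover concentration, the ligand level at which exchange and self-condensation consume X equally fast. At any moment exchange takes the share X*/(X* + [X]). While M holds, exchange is pseudo-first-order in X.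

Sunday's flask starts at 22.0 mM, far above X*. Summing the share as X falls gives X* ln(1 + charge/X*), or 3.51 mM exchanged. The once-exchanged complex has a half-life of 0.96 min by the side-product step, shorter than the run, so I count one side product per exchange.

In Thursday's flask X settles where the feed equals both drains, at 2.75 mM, giving a share of 0.300. There the side-product step, 0.012 s⁻¹, outruns further exchange. The share of the charge, plus Sunday's rule for the ligand left when the feed stops, gives 8.01 mM. Tuesday's flask is Sunday's rule applied to each of 3 portions: 6.98 mM. In Monday's flask I take M as rising with time and X as falling inversely with time, the course of self-condensation alone. On that course exchange runs at X* per feed time and yields about X*, a rough figure that leaves out exchange's own draw on X.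

The weak link is holding M at its charge. I reforge it by putting the mean of M, charge and estimated remainder, into X*. Sunday's becomes 1.07 mM, Thursday's 0.941 mM, Tuesday's 0.971 mM. I commit to Sunday's 3.29 mM, or 16.5%. Thursday's gives 2.85 mM and 6.77 mM, or 33.9%. Tuesday's gives 6.25 mM, or 31.3%, and Monday's 5.88%. The leader is Thursday's.

The forecast names Thursday's, with 12.5%, 24%, 22% and 4.5% for Sunday's, Thursday's, Tuesday's and Monday's, on the ground that “dosing it slowly (Thursday's, then Tuesday's) keeps its concentration low”.

The flasks give 16.9%, 32.3%, 28.5% and 4.81% in that order, and Thursday's leads.

    starting complex + incoming ligand ⇌ leaving ligand + complex with one exchanged (K1 = 1.8, k1 = 0.40 M⁻¹ s⁻¹)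
    complex with one exchanged + incoming ligand ⇌ leaving ligand + complex with two exchanged (K2 = 1.9, k2 = 0.90 M⁻¹ s⁻¹)
    complex with one exchanged → side product (k3 = 0.012 s⁻¹)
    2 incoming ligand → self-condensation product (k4 = 3.4 M⁻¹ s⁻¹)

Thursday's ligand stands at 2.85 mM when the feed ends, beside my 2.85 mM. The neighbouring flask is Thursday's with 0.660 equiv of ligand, or 13.2 mM. With X* at the charge, the level is 2.02 mM and the exchange 6.03 mM. The mean M brings X* to 0.999 mM, the level to 2.09 mM, and the exchange to 5.39 mM, or 27.0% of the starting complex. That flask gives 24.9% side product, with 75% of the starting complex still there.

The numbers of this flask stand for no real mixture, and the outcome is calculated.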